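Gamma leaves less starting material than zeta, 17.5% of the charge against 26.0% as run means, and it was charged with more coupling partner, 6.6 equiv against 4.2 equiv.

in all of them: starting material 0.30 M

| charge | coupling partner | remark | time |
|---|---|---|---|
| zeta | 4.2 equiv | run made earlier |  |
| gamma | 6.6 equiv | run made earlier |  |
| flask | 3.00 equiv |  | 5.0 h |

| run | time / h | starting material / % | product / % |
|---|---|---|---|
| zeta | 0.833 | 24.9 | 51.5 |
| zeta | 1.50 | 26.1 | 51.8 |
| zeta | 2.50 | 27.6 | 52.2 |
| zeta | 3.00 | 26.3 | 52.7 |
| zeta | 4.00 | 25.9 | 51.9 |
| zeta | 5.00 | 25.7 | 51.9 |
| zeta | 6.00 | 25.3 | 50.1 |
| gamma | 0.833 | 16.9 | 57.1 |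
| gamma | 1.50 | 15.5 | 57.3 |
| gamma | 2.50 | 16.9 | 58.0 |
| gamma | 3.00 | 17.9 | 58.9 |
| gamma | 4.00 | 18.8 | 57.8 |
| gamma | 5.00 | 18.0 | 58.8 |
| gamma | 6.00 | 18.7 | 58.2 |

(each reading ± 1 percentage point)

- steps thought possible: starting material + coupling partner <-> adduct; adduct <-> product
- the reaction counts as stopped when no species that holds the starting material changes by six tenths of a point or more over the second half of the time

- why nothing more happens at 5.0 h, or that something still does (forward and back rates have come level / all of the starting material has reacted / the coupling partner has run out first / it is still moving)
- part of the starting material gone at 5.0 h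
- the product standing at 5.0 h, as a percentage of the starting material charged

1. Both runs stay flat within the scatter from the first reading on, so we read them as standing at rest. One coupling partner goes with each starting material taken, so free partner is 1.04 M in zeta and 1.73 M in gamma.

2. Free partner times the fraction left, over the fraction taken, reads 0.364 M in zeta and 0.368 M in gamma. Their mean, 0.366 M, is the even-odds level: the free partner at which as much starting material is taken as left. Odds of taken to left are then free partner over this level.

3. Product per unit taken reads 0.699 in zeta and 0.703 in gamma; we carry 0.701.

4. In our flask, solving the odds gives a level of 65.7% taken and 46.1% product.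

5. Zeta's first reading bounds its mean early slope at 0.902 /h or more. If pace goes with the partner charge, our flask starts at 0.644 /h or faster, a lower bound because zeta was already flat at its first reading, and reaches its knee no later than about 1.02 h, sooner than 5.0 h. If the share holds on the way, product crosses starting material at 58.8% taken, below the level at which the curve runs flat.

The forecast, noting “The two runs agree”, gave forward and back rates have come level, 65.7% gone and 46.3% product. The flask gives forward and back rates have come level, 65.4% gone and 46.2% product.

    starting material + coupling partner ⇌ adduct (K = 0.790 /M, k = 0.00190 /M/s)
    adduct ⇌ product (K = 2.40, k = 0.0300 /s)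

The flask has come to rest: its largest move over the second half is 0 percentage points. At 50.0 h it still shows 65.4% gone and 46.2% product. Its slowest mode has a half-life of 0.0895 h, far shorter than 5.0 h. Free partner at the end is 0.704 M, which over the even-odds level gives 1.92; the flask's own odds stand at 1.89.

With 0.12 M of starting material, at the same equivalents and time, the level gives 45.5% taken, free partner 0.305 M below even odds, and 31.9% product. That neighbour gives 45.1% gone and 31.8% product, with 54.9% of its starting material left.

The readings are calculated for substances that don't exist; scatter was added.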